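**Plan**

1. Locants: ring A is the prenylated resorcinol ring (C1'–C6'), the chain is C1 (C=O), C2 (CHOH), C3 (CH2), and ring B is the 4-hydroxyphenyl ring. The retrosynthesis cuts the four O-protecting bonds first, then C2–C3, then C2–O, then the two aryl–prenyl bonds at C3' and C5'.
2. Forward: resacetophenone is prenylated twice on ring A, protected as MOM (methoxymethyl) ethers, hydroxylated at C2 through its enolate and etherified there. Ring B comes as 4-(methoxymethoxy)benzyl bromide. The two fragments are joined at C2–C3 and one acid step frees all four hydroxyls.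
3. Enabling feature: C2 lies between the C1 carbonyl, which is conjugated to ring A with the C2' oxygen ortho to it, and its own oxygen. The target therefore contains an ortho-alkoxyaryl glycolyl ketone, the substrate type of asymmetric phase-transfer glycolate alkylation. C3 is benzylic and para to the ring B oxygen, so it is available as a reactive benzylic bromide.
4. Stereochemistry: the only stereocentre, C2 (S), is set in the C2–C3 bond formation by enantioface-selective benzylation of the Z-enolate inside a chiral cinchonidinium ion pair. Afterwards only the O–CHAr2 bond of its ether is broken, never a bond at C2.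

Key step: step 7

Remark: bis(4-methoxyphenyl)methyl chloride is taken as a purchasable reagent, and the cinchonidinium salt of step 7 as a known catalyst made from cinchonidine in two routine operations that are not counted.
Remark: in step 8 the three aryl MOM ethers of the non-isolated ketol are expected to fall off in no fixed order, so only the first, defined in-flask intermediate is numbered.

**Step 1**
Reactants: 1 2',4'-dihydroxyacetophenone (resacetophenone); 2 prenyl bromide (2.5 equiv)
Product: 4 1-[2,4-dihydroxy-3,5-bis(3-methylbut-2-en-1-yl)phenyl]ethan-1-one, via 3'-prenyl monoadduct 3 (not isolated)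
Conditions: KOH (10% aq.), 0 °C to rt
Reagents that add atoms: none
Why: Nuclear C-prenylation of a phenoxide: with the C2' hydroxyl tied up by its hydrogen bond to the acetyl group, the C4' phenoxide is alkylated by the allylic bromide at its two ortho carbons C3' and C5', the only ring positions it activates, first between the two oxygens and then at C5', a known but modestly selective reaction that is accepted for its brevity.

**Step 2**
Reactants: 4 diprenylresacetophenone
Product: 6 1-[2,4-bis(methoxymethoxy)-3,5-bis(3-methylbut-2-en-1-yl)phenyl]ethan-1-one, via 4'-O-MOM monoether 5 (not isolated)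
Conditions: NaH, MOMCl, DMF, 0 °C to rt
Reagents that add atoms: chloromethyl methyl ether, COCCl
Why: Williamson-type acetal ether formation: both sodium phenoxides, the free C4' one first and then the hindered, formerly chelated C2' one, are alkylated by the very reactive chloromethyl ether, which removes the acidic protons before the enolate chemistry that follows.

**Step 3**
Reactants: 6 bis-MOM diprenylacetophenone
Product: 8 1-[2,4-bis(methoxymethoxy)-3,5-bis(3-methylbut-2-en-1-yl)phenyl]-2-hydroxyethan-1-one, via potassium enolate 7 (not isolated)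
Conditions: KN(SiMe3)2, THF, −78 °C; then 2-(phenylsulfonyl)-3-phenyloxaziridine, −78 °C; aq. NH4Cl
Reagents that add atoms: 2-(phenylsulfonyl)-3-phenyloxaziridine, O=S(=O)(N1OC1c1ccccc1)c1ccccc1
Why: Enolate hydroxylation with an N-sulfonyloxaziridine (Davis oxidation): the potassium enolate attacks the electrophilic oxaziridine oxygen and the adduct collapses to the C2 alkoxide and the sulfonimine, while the reagent leaves the trisubstituted prenyl double bonds, which a peracid would epoxidise, untouched.

**Step 4**
Reactants: 8 glycolyl ketone
Product: 9 2-[bis(4-methoxyphenyl)methoxy]-1-[2,4-bis(methoxymethoxy)-3,5-bis(3-methylbut-2-en-1-yl)phenyl]ethan-1-one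
Conditions: (4-MeOC6H4)2CHCl, i-Pr2NEt, DMAP (cat.), CH2Cl2, 0 °C to rt
Reagents that add atoms: bis(4-methoxyphenyl)methyl chloride, COc1ccc(C(Cl)c2ccc(OC)cc2)cc1
Why: SN1 etherification in the manner of a tritylation: the chloride ionises to the doubly anisyl-stabilised benzhydryl cation, which the primary C2 hydroxyl captures under amine buffering so that no acid reaches the MOM ethers or prenyl groups, and the group gives the benzhydryl-type steric wall wanted in step 7 while being far more acid-labile than a plain diphenylmethyl ether.

**Step 5**
Reactants: 10 4-hydroxybenzyl alcohol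
Product: 11 [4-(methoxymethoxy)phenyl]methanol
Conditions: MOMCl, K2CO3, acetone, 0 °C to rt
Reagents that add atoms: chloromethyl methyl ether, COCCl
Why: Chemoselective phenol O-alkylation: K2CO3 deprotonates only the phenol, not the benzylic alcohol, and the phenoxide is alkylated by the chloromethyl ether.

**Step 6**
Reactants: 11 MOM-protected benzyl alcohol
Product: 12 1-(bromomethyl)-4-(methoxymethoxy)benzene
Conditions: CBr4, PPh3, CH2Cl2, 0 °C
Reagents that add atoms: carbon tetrabromide, BrC(Br)(Br)Br
Why: Appel bromination: the alkoxyphosphonium ion formed from PPh3 and CBr4 is displaced by bromide under neutral conditions that spare the acid-sensitive MOM ether, and the electron-rich benzylic bromide is used at once without chromatography.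

**Step 7**
Reactants: 9 protected glycolyl ketone (fragment A); 12 benzylic bromide (fragment B, 3 equiv)
Product: 14 (2S)-2-[bis(4-methoxyphenyl)methoxy]-1-[2,4-bis(methoxymethoxy)-3,5-bis(3-methylbut-2-en-1-yl)phenyl]-3-[4-(methoxymethoxy)phenyl]propan-1-one, via cesium Z-enolate 13 (not isolated)
Conditions: O(9)-allyl-N-(2,3,4-trifluorobenzyl)cinchonidinium bromide (10 mol %), CsOH·H2O, CH2Cl2/n-hexane (1:1), −35 °C
Reagents that add atoms: none
Why: Solid CsOH deprotonates C2 of 9 at the interface (C2–H is acidified by the C1 aryl carbonyl and by its own ether oxygen), and the Z-enolate 13, whose geometry is fixed by allylic strain between ring A and the C2 alkoxy group, passes into the organic phase as a tight ion pair with the chiral ammonium cation and attacks bromide 12 in an SN2 reaction to form C2–C3. The closest known reaction type is the asymmetric phase-transfer glycolate alkylation of 2-(diphenylmethoxy)-1-(2,5-dimethoxyphenyl)ethanone with benzylic bromides, which 9 matches in its ortho-alkoxyaryl ketone and its benzhydryl-type ether. No ring is closed. The new stereocentre C2 is set by the catalyst: the quinoline and 2,3,4-trifluorobenzyl walls and the O-allyl group of the cinchonidinium cation cover one enolate face, so the bromide should enter from the open face and give the S configuration, the sense that cinchonidine-derived salts give in this reaction class (the cinchonine-derived pseudoenantiomer would serve if the sense proved opposite). The step needs C- over O-alkylation, mono- over dialkylation and a slow uncatalysed background, which the soft benzylic bromide, the hindered tertiary C2–H of the product and the insolubility of the bare cesium enolate in CH2Cl2/hexane at −35 °C should secure. The MOM ethers, the dianisylmethyl ether and the prenyl groups are inert to hydroxide at this temperature.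

**Step 8**
Reactants: 14 fully protected ketol
Product: 16 Lespeflorin C6, via tris-MOM ketol 15 (not isolated)
Conditions: HCl (1.25 M in MeOH), THF, 0 °C to 30 °C
Reagents that add atoms: none
Why: Acid-catalysed solvolysis of benzhydryl and acetal ethers: the C2–O ether ionises at the bis(4-methoxyphenyl)methyl carbon, not at C2, so the configuration is retained and the cation is trapped by methanol, after which the three aryl MOM acetals are exchanged to dimethoxymethane under acid dilute and cool enough that neither addition of the freed phenols to the prenyl double bonds nor enolisation towards C2 should compete.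

**Compound list**

1 | 1-(2,4-dihydroxyphenyl)ethan-1-one (resacetophenone) | CC(=O)c1ccc(O)cc1O | starting material
2 | 1-bromo-3-methylbut-2-ene (prenyl bromide) | CC(C)=CCBr | starting material
3 | 1-[2,4-dihydroxy-3-(3-methylbut-2-en-1-yl)phenyl]ethan-1-one | CC(=O)c1ccc(O)c(CC=C(C)C)c1O | intermediate
4 | 1-[2,4-dihydroxy-3,5-bis(3-methylbut-2-en-1-yl)phenyl]ethan-1-one | CC(C)=CCc1cc(C(C)=O)c(O)c(CC=C(C)C)c1O | intermediate
5 | 1-[2-hydroxy-4-(methoxymethoxy)-3,5-bis(3-methylbut-2-en-1-yl)phenyl]ethan-1-one | CC(C)=CCc1cc(C(C)=O)c(O)c(CC=C(C)C)c1OCOC | intermediate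
6 | 1-[2,4-bis(methoxymethoxy)-3,5-bis(3-methylbut-2-en-1-yl)phenyl]ethan-1-one | CC(C)=CCc1cc(C(C)=O)c(OCOC)c(CC=C(C)C)c1OCOC | intermediate
7 | potassium 1-[2,4-bis(methoxymethoxy)-3,5-bis(3-methylbut-2-en-1-yl)phenyl]ethen-1-olate | CC(C)=CCc1cc(C(=C)[O-])c(OCOC)c(CC=C(C)C)c1OCOC.[K+] | intermediate
8 | 1-[2,4-bis(methoxymethoxy)-3,5-bis(3-methylbut-2-en-1-yl)phenyl]-2-hydroxyethan-1-one | CC(C)=CCc1cc(C(=O)CO)c(OCOC)c(CC=C(C)C)c1OCOC | intermediate
9 | 2-[bis(4-methoxyphenyl)methoxy]-1-[2,4-bis(methoxymethoxy)-3,5-bis(3-methylbut-2-en-1-yl)phenyl]ethan-1-one | CC(C)=CCc1cc(C(=O)COC(c2ccc(OC)cc2)c2ccc(OC)cc2)c(OCOC)c(CC=C(C)C)c1OCOC | intermediate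
10 | 4-(hydroxymethyl)phenol (4-hydroxybenzyl alcohol) | OCc1ccc(O)cc1 | starting material
11 | [4-(methoxymethoxy)phenyl]methanol | COCOc1ccc(CO)cc1 | intermediate
12 | 1-(bromomethyl)-4-(methoxymethoxy)benzene | COCOc1ccc(CBr)cc1 | intermediate
13 | cesium (Z)-2-[bis(4-methoxyphenyl)methoxy]-1-[2,4-bis(methoxymethoxy)-3,5-bis(3-methylbut-2-en-1-yl)phenyl]ethen-1-olate | CC(C)=CCc1cc(/C([O-])=C/OC(c2ccc(OC)cc2)c2ccc(OC)cc2)c(OCOC)c(CC=C(C)C)c1OCOC.[Cs+] | intermediate
14 | (2S)-2-[bis(4-methoxyphenyl)methoxy]-1-[2,4-bis(methoxymethoxy)-3,5-bis(3-methylbut-2-en-1-yl)phenyl]-3-[4-(methoxymethoxy)phenyl]propan-1-one | CC(C)=CCc1cc(C(=O)[C@@H](OC(c2ccc(OC)cc2)c2ccc(OC)cc2)Cc2ccc(OCOC)cc2)c(OCOC)c(CC=C(C)C)c1OCOC | intermediate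
15 | (2S)-1-[2,4-bis(methoxymethoxy)-3,5-bis(3-methylbut-2-en-1-yl)phenyl]-2-hydroxy-3-[4-(methoxymethoxy)phenyl]propan-1-one | CC(C)=CCc1cc(C(=O)[C@@H](O)Cc2ccc(OCOC)cc2)c(OCOC)c(CC=C(C)C)c1OCOC | intermediate
16 | (2S)-1-[2,4-dihydroxy-3,5-bis(3-methylbut-2-en-1-yl)phenyl]-2-hydroxy-3-(4-hydroxyphenyl)propan-1-one (Lespeflorin C6) | CC(C)=CCc1cc(C(=O)[C@@H](O)Cc2ccc(O)cc2)c(O)c(CC=C(C)C)c1O | target

**Count**

Total steps: 8. Longest linear sequence: 6 steps (1, 2, 3, 4, 7, 8); steps 5 and 6 make fragment B on a side branch.

**Steps most likely to fail**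

Step 7. The enantioface discrimination may erode because ring A, with its C2' MOM ether buttressed by the C3' prenyl group, is bulkier than the aryl groups on which the ion-pair model rests, and the electron-rich bromide may be lost to hydrolysis before the enolate consumes it. The fallback keeps the C2–C3 bond as an enolate benzylation but moves stereocontrol to a reagent-controlled oxygenation. It sets out from compounds 6 and 12 and returns at compound 15. Ketone 6 is deprotonated with LiN(i-Pr)2 in THF at −78 °C to lithium 1-[2,4-bis(methoxymethoxy)-3,5-bis(3-methylbut-2-en-1-yl)phenyl]ethen-1-olate F1, which is benzylated by 12 to the dihydrochalcone 1-[2,4-bis(methoxymethoxy)-3,5-bis(3-methylbut-2-en-1-yl)phenyl]-3-[4-(methoxymethoxy)phenyl]propan-1-one F2. NaN(SiMe3)2 in THF at −78 °C then should give sodium (Z)-1-[2,4-bis(methoxymethoxy)-3,5-bis(3-methylbut-2-en-1-yl)phenyl]-3-[4-(methoxymethoxy)phenyl]prop-1-en-1-olate F3. This is hydroxylated with an enantiopure (8,8-dichlorocamphorylsulfonyl)oxaziridine (asymmetric Davis oxidation), using the antipode that gives S-configured 2-hydroxy-1-arylpropan-1-ones from Z-enolates. The product is compound 15, here isolated, and its three MOM ethers are removed as in step 8 to give 16.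

Step 1. Regiocontrol of the phenoxide alkylation may be lost to O-prenylation, to arrest at the monoprenyl stage and to geminal dialkylation at C3', leaving little of the 3',5'-diprenyl product. The fallback fixes both positions with halogens and sets out from compound 1, returning at compound 6. Twofold electrophilic bromination (Br2, AcOH, rt) at the two carbons ortho to the C4' hydroxyl should give 1-(3,5-dibromo-2,4-dihydroxyphenyl)ethan-1-one F4. Protection (NaH, MOMCl, DMF) gives 1-[3,5-dibromo-2,4-bis(methoxymethoxy)phenyl]ethan-1-one F5. A twofold Stille coupling with tributyl(3-methylbut-2-en-1-yl)stannane (Pd(PPh3)4, LiCl, DMF, 90 °C) then places both prenyl groups regiospecifically and delivers 6.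

Step 8. While the slowest MOM ether is still being cleaved, the phenols already freed may add to the neighbouring prenyl double bonds under acid catalysis (chroman formation), and prolonged acid may erode the C2 configuration through enolisation. The fallback replaces protic solvolysis by two aprotic operations; it sets out from compound 14, passes through compound 15 and ends at compound 16, making no new compound. DDQ in CH2Cl2/pH 7 buffer at 0 °C removes the bis(4-methoxyphenyl)methyl ether oxidatively by hydride abstraction at the benzhydryl carbon to give 15, here isolated. ZnBr2 and n-PrSH in CH2Cl2 at 0 °C then cleave the three MOM ethers within minutes by thiol capture of the oxocarbenium ions, without a Brønsted acid bath, to give 16.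

**Further compounds**

F1 | step 7 | lithium 1-[2,4-bis(methoxymethoxy)-3,5-bis(3-methylbut-2-en-1-yl)phenyl]ethen-1-olate | CC(C)=CCc1cc(C(=C)[O-])c(OCOC)c(CC=C(C)C)c1OCOC.[Li+]
F2 | step 7 | 1-[2,4-bis(methoxymethoxy)-3,5-bis(3-methylbut-2-en-1-yl)phenyl]-3-[4-(methoxymethoxy)phenyl]propan-1-one | CC(C)=CCc1cc(C(=O)CCc2ccc(OCOC)cc2)c(OCOC)c(CC=C(C)C)c1OCOC
F3 | step 7 | sodium (Z)-1-[2,4-bis(methoxymethoxy)-3,5-bis(3-methylbut-2-en-1-yl)phenyl]-3-[4-(methoxymethoxy)phenyl]prop-1-en-1-olate | CC(C)=CCc1cc(/C([O-])=C/Cc2ccc(OCOC)cc2)c(OCOC)c(CC=C(C)C)c1OCOC.[Na+]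
F4 | step 1 | 1-(3,5-dibromo-2,4-dihydroxyphenyl)ethan-1-one | CC(=O)c1cc(Br)c(O)c(Br)c1O
F5 | step 1 | 1-[3,5-dibromo-2,4-bis(methoxymethoxy)phenyl]ethan-1-one | CC(=O)c1cc(Br)c(OCOC)c(Br)c1OCOC
F0 | step 8 | none | none
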